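## Retrosynthetic overview

1. Target 24 comes from its 5'-O-silyl ether 23 by fluoride. Ring A of 23 is closed last by forming C4–C5: the acetyl CH3 enolate of keto ester 21 attacks the furan-3-carboxylate, and the resulting dione aromatises by tautomerism.
2. Feature used: ring A (C3a–C4–C5–C6–C7–C7a) is a resorcinol fused to the furan. C4–OH sits on the carbon bonded to furan C3, C6–OH is 1,3 to it across C5–H, and C7 (bearing the 2-methylbut-3-en-2-yl group) is bonded to furan C2. Hence C4 is an ester carbon on furan C3, C6/C5 an acetyl group, and C7 an sp3 methine on furan C2 that can receive its quaternary neighbour before any arene exists.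
3. 21 comes from Suzuki coupling of bromofuran ketone 13 (bromine on the carbon that becomes benzofuran C2) with ring B boronate 20.
4. 13 comes from prenyl furylacetate 7 by Ireland–Claisen rearrangement (C7–quaternary bond) and acid-to-methyl-ketone conversion; the furan comes from a Feist–Benary reaction of 1 and 2, then C5 bromination.
5. 20 comes from phenol 14 by silylation, lithiation between Br and OMe with prenylation, and bromine-to-boron exchange. Ring order: furan (step 1), ring B bought in, ring A (step 11).

Key step: step 11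

Assumption: the target has no stereocentre; compounds 10–13, 21 and 22 are racemic at the carbon that becomes aromatic C7. Chloroacetaldehyde is used as its commercial aqueous solution. Benzofuran numbering is used for ring A and primed locants for ring B.

## Route

Step 1
Reactants: 1 dimethyl 3-oxoglutarate; 2 chloroacetaldehyde
Product: 3 methyl 2-(2-methoxy-2-oxoethyl)furan-3-carboxylate
Conditions: pyridine, 50% aq. ClCH2CHO, 50 °C
Reagents that add atoms: none
Why: Feist–Benary furan synthesis, in which the doubly activated C2–H of the β-keto ester adds to the aldehyde, the enol oxygen displaces chloride and loss of water aromatises, placing the CH2CO2Me arm on C2, the ester on C3 and leaving C5 free.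

Step 2
Reactants: 3 methyl 2-(2-methoxy-2-oxoethyl)furan-3-carboxylate
Product: 4 methyl 5-bromo-2-(2-methoxy-2-oxoethyl)furan-3-carboxylate
Conditions: NBS, DMF, 0 °C → rt, dark
Reagents that add atoms: N-bromosuccinimide, O=C1CCC(=O)N1Br
Why: Electrophilic aromatic bromination should go to C5, the only free α-position of the furan, in preference to the ester-flanked C4 or the side-chain methylene.

Step 3
Reactants: 4 methyl 5-bromo-2-(2-methoxy-2-oxoethyl)furan-3-carboxylate
Product: 5 2-[5-bromo-3-(methoxycarbonyl)furan-2-yl]acetic acid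
Conditions: LiOH·H2O (1.05 equiv), THF/H2O, 0 °C; then 1 M HCl
Reagents that add atoms: lithium hydroxide, [Li+].[OH-] (its oxygen becomes the acid OH)
Why: Chemoselective saponification, since the unconjugated acetic ester is much more electrophilic than the furan-3-carboxylate (a vinylogous carbonate), so one equivalent of hydroxide at 0 °C should cleave only the side-chain ester.

Step 4
Reactants: 5 2-[5-bromo-3-(methoxycarbonyl)furan-2-yl]acetic acid; 6 prenol (3-methylbut-2-en-1-ol)
Product: 7 methyl 5-bromo-2-{2-[(3-methylbut-2-en-1-yl)oxy]-2-oxoethyl}furan-3-carboxylate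
Conditions: EDC·HCl, DMAP (cat.), CH2Cl2, 0 °C → rt
Reagents that add atoms: none
Why: Steglich esterification (carbodiimide activation, DMAP acyl transfer) runs under near-neutral conditions that leave the bromofuran, the methyl ester and the prenyl alkene untouched.

Step 5
Reactants: 7 methyl 5-bromo-2-{2-[(3-methylbut-2-en-1-yl)oxy]-2-oxoethyl}furan-3-carboxylate
Product: 11 2-[5-bromo-3-(methoxycarbonyl)furan-2-yl]-3,3-dimethylpent-4-enoic acid (racemic), via lithium enolate 8 (not isolated), via silyl ketene acetal 9 (not isolated), via trimethylsilyl ester 10 (not isolated)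
Conditions: LiN(SiMe3)2 (1.2 equiv), THF, −78 °C; Me3SiCl; −78 → 65 °C; then 1 M HCl
Reagents that add atoms: chlorotrimethylsilane, C[Si](C)(C)Cl (silyl group carried in 9 and 10 only); LiN(SiMe3)2, [Li+].C[Si](C)(C)[N-][Si](C)(C)C (lithium in 8 only); no reagent atom other than hydrogen stays in 11
Why: Ireland–Claisen rearrangement, in which the doubly activated methylene is deprotonated, O-silylated and joined to the dimethyl-substituted alkene terminus by a chair [3,3] shift, so the 2-methylbut-3-en-2-yl group arrives with full allylic transposition and the single new stereocentre is formed racemic (it later becomes aromatic C7).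

Step 6
Reactants: 11 2-[5-bromo-3-(methoxycarbonyl)furan-2-yl]-3,3-dimethylpent-4-enoic acid
Product: 13 methyl 5-bromo-2-(4,4-dimethyl-2-oxohex-5-en-3-yl)furan-3-carboxylate (racemic), via acid chloride 12 (not isolated)
Conditions: (COCl)2, DMF (cat.), CH2Cl2, 0 °C → rt, evaporate; Me2CuLi (from MeLi and CuBr·SMe2, 3 equiv), Et2O, −78 °C; aq. NH4Cl
Reagents that add atoms: lithium dimethylcuprate, [Li+].C[Cu-]C (made from methyllithium, [Li]C; gives the acetyl CH3 of 13); oxalyl chloride, O=C(Cl)C(=O)Cl (chlorine in 12 only)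
Why: Acid chloride formation followed by acylation of a Gilman cuprate, which stops at the ketone and at −78 °C should not touch the methyl ester, the bromofuran or the vinyl group.

Step 7
Reactants: 14 3-bromo-5-methoxyphenol
Product: 15 (3-bromo-5-methoxyphenoxy)triisopropylsilane
Conditions: iPr3SiCl, imidazole, DMF, rt
Reagents that add atoms: chlorotriisopropylsilane, CC(C)[Si](Cl)(C(C)C)C(C)C
Why: Standard phenol silylation; the bulky silyl ether shields the positions next to its oxygen from metalation and is removable by fluoride at the end.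

Step 8
Reactants: 15 (3-bromo-5-methoxyphenoxy)triisopropylsilane
Product: 18 [3-bromo-5-methoxy-4-(3-methylbut-2-en-1-yl)phenoxy]triisopropylsilane, via aryllithium 16 (not isolated), via arylcopper 17 (not isolated)
Conditions: lithium 2,2,6,6-tetramethylpiperidide (from the amine and n-BuLi), THF, −78 °C; CuBr·SMe2 (THF/Me2S solution), −78 °C; prenyl bromide, −78 → 0 °C
Reagents that add atoms: 1-bromo-3-methylbut-2-ene (prenyl bromide), CC(C)=CCBr; lithium 2,2,6,6-tetramethylpiperidide, [Li+].CC1(C)CCCC(C)(C)[N-]1 (lithium in 16 only); CuBr·SMe2, [Cu]Br.CSC (copper in 17 only)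
Why: Directed ortho-metalation, since the proton between bromine and methoxy is the most acidic and the only one not shielded by the silyl group and the hindered amide base does not exchange bromine; transmetalation to copper should then give substitution of prenyl bromide at its primary carbon.

Step 9
Reactants: 18 [3-bromo-5-methoxy-4-(3-methylbut-2-en-1-yl)phenoxy]triisopropylsilane
Product: 20 2-[3-methoxy-2-(3-methylbut-2-en-1-yl)-5-(triisopropylsilyloxy)phenyl]-4,4,5,5-tetramethyl-1,3,2-dioxaborolane, via aryllithium 19 (not isolated)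
Conditions: n-BuLi, THF, −78 °C, 15 min; iPrOBpin, −78 °C → rt; aq. NH4Cl
Reagents that add atoms: 2-isopropoxy-4,4,5,5-tetramethyl-1,3,2-dioxaborolane, CC(C)OB1OC(C)(C)C(C)(C)O1; n-butyllithium, [Li]CCCC (lithium in 19 only)
Why: Bromine–lithium exchange at −78 °C is faster than any deprotonation of the allylic or benzylic positions, and the aryllithium is trapped at boron (borylation of an organolithium).

Step 10
Reactants: 13 methyl 5-bromo-2-(4,4-dimethyl-2-oxohex-5-en-3-yl)furan-3-carboxylate; 20 2-[3-methoxy-2-(3-methylbut-2-en-1-yl)-5-(triisopropylsilyloxy)phenyl]-4,4,5,5-tetramethyl-1,3,2-dioxaborolane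
Product: 21 methyl 2-(4,4-dimethyl-2-oxohex-5-en-3-yl)-5-[3-methoxy-2-(3-methylbut-2-en-1-yl)-5-(triisopropylsilyloxy)phenyl]furan-3-carboxylate (racemic)
Conditions: Pd(dppf)Cl2 (5 mol %), K3PO4, 1,4-dioxane/H2O (9:1), 70 °C
Reagents that add atoms: none
Why: Suzuki–Miyaura coupling of an α-bromofuran (fast oxidative addition) with a mono-ortho-substituted arylboronate, under a phosphate base that should leave ketone, ester and silyl ether intact and is too weak to trigger the ring closure of step 11.

Step 11
Reactants: 21 methyl 2-(4,4-dimethyl-2-oxohex-5-en-3-yl)-5-[3-methoxy-2-(3-methylbut-2-en-1-yl)-5-(triisopropylsilyloxy)phenyl]furan-3-carboxylate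
Product: 23 2-[3-methoxy-2-(3-methylbut-2-en-1-yl)-5-(triisopropylsilyloxy)phenyl]-7-(2-methylbut-3-en-2-yl)-1-benzofuran-4,6-diol, via benzofurandione 22 (not isolated)
Conditions: KOtBu (3.5 equiv), degassed THF, 0 °C → rt (50 °C if slow), argon; aq. NH4Cl, 0 °C
Reagents that add atoms: none
Why: Intramolecular Claisen (Dieckmann-type) condensation, the furan counterpart of the base-mediated closure of 2-(2-oxopropyl)benzoates to naphthalene-1,3-diols: tert-butoxide first removes the acidic methine proton at future C7, and proton exchange makes the terminal acetyl enolate (future C5) available. That enolate attacks the furan-3-carboxylate carbonyl (future C4) in a favoured 6-(enolendo)-exo-trig closure, methoxide leaves and dione 22 results. Enolisation of 22 toward C5 and C7 gives the aromatic 4,6-diol, held as its phenoxide by the excess base, which makes the sequence irreversible and drains the unproductive C7 enolate through the equilibrium. The only selectivity needed is which enolate site is acylated: C7 cannot reach the ester (a four-membered ring would result) and O-acylation to the enol lactone is reversed by alkoxide, so the material should funnel to 23. No stereocentre is formed (the one in 21 is erased on aromatisation), neither alkene meets acid, oxidant or metal, and any silyl ether cleaved by the liberated methoxide would simply give 24 early.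

Step 12
Reactants: 23 2-[3-methoxy-2-(3-methylbut-2-en-1-yl)-5-(triisopropylsilyloxy)phenyl]-7-(2-methylbut-3-en-2-yl)-1-benzofuran-4,6-diol
Product: 24 2-[5-hydroxy-3-methoxy-2-(3-methylbut-2-en-1-yl)phenyl]-7-(2-methylbut-3-en-2-yl)-1-benzofuran-4,6-diol (CNP0169501.0)
Conditions: Bu4NF, AcOH (1:1), THF, 0 °C
Reagents that add atoms: none
Why: Fluoride-induced cleavage of the aryl silyl ether; the acetic acid buffer keeps the electron-rich triphenol protonated and is far too weak to add the C6–OH across the neighbouring 2-methylbut-3-en-2-yl alkene.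

## Compound list

1 | dimethyl 3-oxoglutarate | COC(=O)CC(=O)CC(=O)OC | starting material
2 | chloroacetaldehyde | O=CCCl | starting material
3 | methyl 2-(2-methoxy-2-oxoethyl)furan-3-carboxylate | COC(=O)Cc1occc1C(=O)OC | intermediate
4 | methyl 5-bromo-2-(2-methoxy-2-oxoethyl)furan-3-carboxylate | COC(=O)Cc1oc(Br)cc1C(=O)OC | intermediate
5 | 2-[5-bromo-3-(methoxycarbonyl)furan-2-yl]acetic acid | OC(=O)Cc1oc(Br)cc1C(=O)OC | intermediate
6 | prenol (3-methylbut-2-en-1-ol) | CC(C)=CCO | starting material
7 | methyl 5-bromo-2-{2-[(3-methylbut-2-en-1-yl)oxy]-2-oxoethyl}furan-3-carboxylate | COC(=O)c1cc(Br)oc1CC(=O)OCC=C(C)C | intermediate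
8 | lithium enolate of 7 (not isolated; enolate geometry not controlled) | [Li+].COC(=O)c1cc(Br)oc1C=C([O-])OCC=C(C)C | intermediate
9 | trimethylsilyl ketene acetal of 7 (not isolated; geometry not controlled and without consequence) | COC(=O)c1cc(Br)oc1C=C(O[Si](C)(C)C)OCC=C(C)C | intermediate
10 | trimethylsilyl 2-[5-bromo-3-(methoxycarbonyl)furan-2-yl]-3,3-dimethylpent-4-enoate (racemic, not isolated) | COC(=O)c1cc(Br)oc1C(C(=O)O[Si](C)(C)C)C(C)(C)C=C | intermediate
11 | 2-[5-bromo-3-(methoxycarbonyl)furan-2-yl]-3,3-dimethylpent-4-enoic acid (racemic) | COC(=O)c1cc(Br)oc1C(C(=O)O)C(C)(C)C=C | intermediate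
12 | 2-[5-bromo-3-(methoxycarbonyl)furan-2-yl]-3,3-dimethylpent-4-enoyl chloride (racemic, not isolated) | COC(=O)c1cc(Br)oc1C(C(=O)Cl)C(C)(C)C=C | intermediate
13 | methyl 5-bromo-2-(4,4-dimethyl-2-oxohex-5-en-3-yl)furan-3-carboxylate (racemic) | COC(=O)c1cc(Br)oc1C(C(C)=O)C(C)(C)C=C | intermediate
14 | 3-bromo-5-methoxyphenol | COc1cc(O)cc(Br)c1 | starting material
15 | (3-bromo-5-methoxyphenoxy)triisopropylsilane | COc1cc(O[Si](C(C)C)(C(C)C)C(C)C)cc(Br)c1 | intermediate
16 | [2-bromo-6-methoxy-4-(triisopropylsilyloxy)phenyl]lithium (not isolated) | COc1cc(O[Si](C(C)C)(C(C)C)C(C)C)cc(Br)c1[Li] | intermediate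
17 | [2-bromo-6-methoxy-4-(triisopropylsilyloxy)phenyl]copper (not isolated) | COc1cc(O[Si](C(C)C)(C(C)C)C(C)C)cc(Br)c1[Cu] | intermediate
18 | [3-bromo-5-methoxy-4-(3-methylbut-2-en-1-yl)phenoxy]triisopropylsilane | COc1cc(O[Si](C(C)C)(C(C)C)C(C)C)cc(Br)c1CC=C(C)C | intermediate
19 | [3-methoxy-2-(3-methylbut-2-en-1-yl)-5-(triisopropylsilyloxy)phenyl]lithium (not isolated) | COc1cc(O[Si](C(C)C)(C(C)C)C(C)C)cc([Li])c1CC=C(C)C | intermediate
20 | 2-[3-methoxy-2-(3-methylbut-2-en-1-yl)-5-(triisopropylsilyloxy)phenyl]-4,4,5,5-tetramethyl-1,3,2-dioxaborolane | COc1cc(O[Si](C(C)C)(C(C)C)C(C)C)cc(B2OC(C)(C)C(C)(C)O2)c1CC=C(C)C | intermediate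
21 | methyl 2-(4,4-dimethyl-2-oxohex-5-en-3-yl)-5-[3-methoxy-2-(3-methylbut-2-en-1-yl)-5-(triisopropylsilyloxy)phenyl]furan-3-carboxylate (racemic) | COC(=O)c1cc(-c2cc(O[Si](C(C)C)(C(C)C)C(C)C)cc(OC)c2CC=C(C)C)oc1C(C(C)=O)C(C)(C)C=C | intermediate
22 | 2-[3-methoxy-2-(3-methylbut-2-en-1-yl)-5-(triisopropylsilyloxy)phenyl]-7-(2-methylbut-3-en-2-yl)-1-benzofuran-4,6(5H,7H)-dione (racemic, not isolated) | C=CC(C)(C)C1C(=O)CC(=O)c2cc(-c3cc(O[Si](C(C)C)(C(C)C)C(C)C)cc(OC)c3CC=C(C)C)oc21 | intermediate
23 | 2-[3-methoxy-2-(3-methylbut-2-en-1-yl)-5-(triisopropylsilyloxy)phenyl]-7-(2-methylbut-3-en-2-yl)-1-benzofuran-4,6-diol | C=CC(C)(C)c1c(O)cc(O)c2cc(-c3cc(O[Si](C(C)C)(C(C)C)C(C)C)cc(OC)c3CC=C(C)C)oc12 | intermediate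
24 | 2-[5-hydroxy-3-methoxy-2-(3-methylbut-2-en-1-yl)phenyl]-7-(2-methylbut-3-en-2-yl)-1-benzofuran-4,6-diol (CNP0169501.0) | C=CC(C)(C)c1c(O)cc(O)c2cc(-c3cc(O)cc(OC)c3CC=C(C)C)oc12 | target

## Step count and risk

Total step count: 12. Longest linear sequence: 9 steps (steps 1–6, 10–12, from dimethyl 3-oxoglutarate); the ring B branch (steps 7–9) joins at step 10.

**Step 11 (ring A closure).** The base may park the substrate as the hindered C7 enolate while the electron-rich furan ester, a vinylogous carbonate, is attacked only slowly; ester cleavage by adventitious hydroxide or intermolecular condensation could then outrun ring closure. The fallback sets out from 11 (with 20) and comes back at 24; it makes C5 the most acidic carbon by adding an ester activating group. Acid 11 would be coupled with boronate 20 under the conditions of step 10 (one extra equivalent of K3PO4) to give 2-{3-(methoxycarbonyl)-5-[3-methoxy-2-(3-methylbut-2-en-1-yl)-5-(triisopropylsilyloxy)phenyl]furan-2-yl}-3,3-dimethylpent-4-enoic acid F1. Activation with 1,1'-carbonyldiimidazole and reaction with Mg(O2CCH2CO2Me)2 in THF (Masamune homologation) should give the β-keto ester methyl 4-{3-(methoxycarbonyl)-5-[3-methoxy-2-(3-methylbut-2-en-1-yl)-5-(triisopropylsilyloxy)phenyl]furan-2-yl}-5,5-dimethyl-3-oxohept-6-enoate F2. NaH in THF should then close ring A by Dieckmann condensation of the 1,3-dicarbonyl carbon onto the furan ester, giving methyl 4,6-dihydroxy-2-[3-methoxy-2-(3-methylbut-2-en-1-yl)-5-(triisopropylsilyloxy)phenyl]-7-(2-methylbut-3-en-2-yl)-1-benzofuran-5-carboxylate F3. Aqueous KOH in methanol at reflux under argon should saponify this 2,6-dihydroxybenzoate, decarboxylate it and cleave the silyl ether in one operation, giving 24 after buffering to pH 5.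

**Step 8 (ring B prenylation).** The ortho-bromoaryllithium can lose LiBr to an aryne while the transmetalation and alkylation are warmed, and the arylcopper can attack prenyl bromide at its tertiary terminus to give the branched isomer. The fallback sets out from 15 (through aryllithium 16) and comes back at 18; it replaces the aryl–allyl substitution by a benzylic coupling with an alkenyl nucleophile, which cannot transpose. Aryllithium 16 would be quenched at −78 °C with DMF to give 2-bromo-6-methoxy-4-(triisopropylsilyloxy)benzaldehyde F4. NaBH4 in THF/EtOH at 0 °C should give [2-bromo-6-methoxy-4-(triisopropylsilyloxy)phenyl]methanol F5, and CBr4/PPh3 in CH2Cl2 (Appel reaction) should give [3-bromo-4-(bromomethyl)-5-methoxyphenoxy]triisopropylsilane F6. This would be used at once with Me2C=CHMgBr and catalytic Li2CuCl4 in THF at −20 °C (Kochi-type coupling at the benzylic bromide, the aryl bromide staying inert) to give 18.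

**Step 5 (Ireland–Claisen).** The sigmatropic shift must pass through a congested transition state that builds a quaternary carbon next to a fully substituted furan position; while it is slow, the silyl ketene acetal may fragment to a ketene and silyl prenyl ether or be C-silylated. The fallback sets out from 5 and comes back at 11; it installs the quaternary carbon by propargylic alkylation and semi-hydrogenation. Acid 5 would be converted with tert-butyl 2,2,2-trichloroacetimidate and catalytic BF3·OEt2 into methyl 5-bromo-2-[2-(tert-butoxy)-2-oxoethyl]furan-3-carboxylate F7. Its sodium enolate (NaH, THF) would be alkylated with 3-chloro-3-methylbut-1-yne and catalytic CuCl, the known tertiary-propargyl alkylation of malonate-type carbanions, to give methyl 5-bromo-2-[1-(tert-butoxy)-3,3-dimethyl-1-oxopent-4-yn-2-yl]furan-3-carboxylate F8. Semi-hydrogenation (H2, Pd on CaCO3 poisoned with Pb(OAc)2, quinoline, EtOAc) should give methyl 5-bromo-2-[1-(tert-butoxy)-3,3-dimethyl-1-oxopent-4-en-2-yl]furan-3-carboxylate F9, and CF3CO2H in CH2Cl2 should cleave the tert-butyl ester to 11.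

## Further compounds

F1 | step 11 | 2-{3-(methoxycarbonyl)-5-[3-methoxy-2-(3-methylbut-2-en-1-yl)-5-(triisopropylsilyloxy)phenyl]furan-2-yl}-3,3-dimethylpent-4-enoic acid (racemic) | COC(=O)c1cc(-c2cc(O[Si](C(C)C)(C(C)C)C(C)C)cc(OC)c2CC=C(C)C)oc1C(C(=O)O)C(C)(C)C=C
F2 | step 11 | methyl 4-{3-(methoxycarbonyl)-5-[3-methoxy-2-(3-methylbut-2-en-1-yl)-5-(triisopropylsilyloxy)phenyl]furan-2-yl}-5,5-dimethyl-3-oxohept-6-enoate (racemic) | COC(=O)CC(=O)C(c1oc(-c2cc(O[Si](C(C)C)(C(C)C)C(C)C)cc(OC)c2CC=C(C)C)cc1C(=O)OC)C(C)(C)C=C
F3 | step 11 | methyl 4,6-dihydroxy-2-[3-methoxy-2-(3-methylbut-2-en-1-yl)-5-(triisopropylsilyloxy)phenyl]-7-(2-methylbut-3-en-2-yl)-1-benzofuran-5-carboxylate | COC(=O)c1c(O)c(C(C)(C)C=C)c2oc(-c3cc(O[Si](C(C)C)(C(C)C)C(C)C)cc(OC)c3CC=C(C)C)cc2c1O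
F4 | step 8 | 2-bromo-6-methoxy-4-(triisopropylsilyloxy)benzaldehyde | COc1cc(O[Si](C(C)C)(C(C)C)C(C)C)cc(Br)c1C=O
F5 | step 8 | [2-bromo-6-methoxy-4-(triisopropylsilyloxy)phenyl]methanol | COc1cc(O[Si](C(C)C)(C(C)C)C(C)C)cc(Br)c1CO
F6 | step 8 | [3-bromo-4-(bromomethyl)-5-methoxyphenoxy]triisopropylsilane | COc1cc(O[Si](C(C)C)(C(C)C)C(C)C)cc(Br)c1CBr
F7 | step 5 | methyl 5-bromo-2-[2-(tert-butoxy)-2-oxoethyl]furan-3-carboxylate | COC(=O)c1cc(Br)oc1CC(=O)OC(C)(C)C
F8 | step 5 | methyl 5-bromo-2-[1-(tert-butoxy)-3,3-dimethyl-1-oxopent-4-yn-2-yl]furan-3-carboxylate (racemic) | COC(=O)c1cc(Br)oc1C(C(=O)OC(C)(C)C)C(C)(C)C#C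
F9 | step 5 | methyl 5-bromo-2-[1-(tert-butoxy)-3,3-dimethyl-1-oxopent-4-en-2-yl]furan-3-carboxylate (racemic) | COC(=O)c1cc(Br)oc1C(C(=O)OC(C)(C)C)C(C)(C)C=C
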